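**Retrosynthetic overview**
1. The 1H-pyrrole ring is bought intact as 1H-pyrrole-2-carbaldehyde, so no ring is formed; the last operation only frees the CH2OH group from a silyl ether.
2. Key disconnection: the C4–C5 bond of the 16-methylheptadecanoyl chain (ketone carbon = C1, bonded to pyrrole C2). It is cut into two primary alkyl radicals, each released from a carboxylic acid N-hydroxyphthalimide ester and joined by nickel-electrocatalytic doubly decarboxylative coupling.
3. Enabling feature: C4 and C5 are unbranched CH2 carbons with no stereocentre or heteroatom nearby, and C4 is the γ-carbon of the pyrrolyl ketone. C1–C4 plus one carboxyl carbon is therefore a glutaryl unit, and C5–C17 plus one carboxyl carbon is commercial 13-methyltetradecanoic acid. The electron-poor 2-acyl-1H-pyrrole ring is safe under cathodic conditions.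
4. Keto acid half: C5-acylation of the N-magnesium salt of 2-(silyloxymethyl)-1H-pyrrole with glutaric anhydride; that pyrrole comes from reduction and O-silylation of the aldehyde.

Key step: step 6

Remark on the chemistry: the target has no stereocentre and no stereogenic double bond, so it is one achiral compound and no step needs stereocontrol.

**Route**

Step 1
Reactants: 1 1H-pyrrole-2-carbaldehyde
Product: 2 (1H-pyrrol-2-yl)methanol
Conditions: NaBH4, MeOH/THF, 0 °C; aq NaHCO3 work-up, crude used at once
Reagents that add atoms: none
Why: Borohydride reduction of the heteroaryl aldehyde to the primary alcohol; the work-up is kept basic and the product is not stored, because 2-(hydroxymethyl)pyrroles ionise to azafulvenium ions under acid.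

Step 2
Reactants: 2 (1H-pyrrol-2-yl)methanol
Product: 3 2-({[tert-butyl(diphenyl)silyl]oxy}methyl)-1H-pyrrole
Conditions: TBDPSCl, imidazole, DMF, 0 °C to rt
Reagents that add atoms: tert-butyl(chloro)diphenylsilane, CC(C)(C)[Si](Cl)(c1ccccc1)c1ccccc1
Why: Imidazole-promoted O-silylation of the primary alcohol should be much faster than N-silylation of the weakly acidic pyrrole N–H and gives a bulky, base-stable ether that blocks azafulvene formation.

Step 3
Reactants: 3 2-({[tert-butyl(diphenyl)silyl]oxy}methyl)-1H-pyrrole; 4 glutaric anhydride
Product: 6 5-[5-({[tert-butyl(diphenyl)silyl]oxy}methyl)-1H-pyrrol-2-yl]-5-oxopentanoic acid, via N-bromomagnesio pyrrole 5 (not isolated)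
Conditions: 3 (2 equiv), EtMgBr (2 equiv), THF, 0 °C; then 4 (1 equiv), −40 to 0 °C; aq NH4Cl, then citric acid to pH 4–5
Reagents that add atoms: ethylmagnesium bromide, CC[Mg]Br (its MgBr is present only in intermediate 5; no atoms remain in 6)
Why: C-acylation of a pyrrolylmagnesium halide (Oddo-type reaction), in which the N-magnesiated ambident anion should be acylated at its free α-carbon C5 and the opened anhydride is left as a magnesium carboxylate that resists a second addition, while the second equivalent of 5 only deprotonates the more acidic acylpyrrole N–H and is recovered as 3.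

Step 4
Reactants: 6 5-[5-({[tert-butyl(diphenyl)silyl]oxy}methyl)-1H-pyrrol-2-yl]-5-oxopentanoic acid
Product: 7 1,3-dioxoisoindolin-2-yl 5-[5-({[tert-butyl(diphenyl)silyl]oxy}methyl)-1H-pyrrol-2-yl]-5-oxopentanoate
Conditions: N-hydroxyphthalimide, DIC, DMAP (cat.), CH2Cl2, rt
Reagents that add atoms: N-hydroxyphthalimide, ON1C(=O)c2ccccc2C1=O
Why: Carbodiimide (Steglich-type) esterification should give the redox-active ester, since the acylpyrrole N–H is non-nucleophilic and the silyl ether and ketone are inert.

Step 5
Reactants: 8 13-methyltetradecanoic acid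
Product: 9 1,3-dioxoisoindolin-2-yl 13-methyltetradecanoate
Conditions: N-hydroxyphthalimide, DIC, DMAP (cat.), CH2Cl2, rt
Reagents that add atoms: N-hydroxyphthalimide, ON1C(=O)c2ccccc2C1=O
Why: The same Steglich-type esterification on a plain fatty acid should give the second redox-active ester without complication.

Step 6
Reactants: 7 1,3-dioxoisoindolin-2-yl 5-[5-({[tert-butyl(diphenyl)silyl]oxy}methyl)-1H-pyrrol-2-yl]-5-oxopentanoate; 9 1,3-dioxoisoindolin-2-yl 13-methyltetradecanoate
Product: 10 1-[5-({[tert-butyl(diphenyl)silyl]oxy}methyl)-1H-pyrrol-2-yl]-16-methylheptadecan-1-one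
Conditions: 7 (1 equiv), 9 (3 equiv), NiCl2·6H2O (20 mol%), 2,2':6',2''-terpyridine (20 mol%), AgNO3 (30 mol%), NMP, Mg anode/RVC cathode, undivided cell, constant current, rt; aq NH4Cl work-up
Reagents that add atoms: none
Why: Cathodic reduction gives low-valent terpyridine–nickel, and single-electron transfer from it and from the silver-coated cathode to each N-acyloxyphthalimide triggers N–O cleavage and loss of CO2, giving the 12-methyltridecyl and 4-oxo-4-(pyrrol-2-yl)butyl radicals, which are captured in turn at nickel and leave by reductive elimination as the C4–C5 bond while the magnesium anode is consumed to Mg2+. The closest known reaction type is the nickel-electrocatalytic doubly decarboxylative C(sp3)–C(sp3) cross-coupling of two redox-active esters, which is established for pairs of primary alkyl acids bearing polar functionality. No ring is closed and no stereocentre is created, so only chemoselectivity has to be secured. Cross-coupling over homo-coupling is statistical and is favoured by running the simple ester 9 in threefold excess over 7, the hydrocarbon dimer of the iso-alkyl chain being removed by chromatography. The reductive medium should leave the oxidation-sensitive pyrrole untouched, and the acylpyrrole ketone should be reduced only well beyond the potential at which the phthalimide esters react. The radical from 7 sits γ to the carbonyl, so it is not stabilised, cannot fragment, and its six-membered cyclisation onto pyrrole C3 should be slower than capture by nickel.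

Step 7
Reactants: 10 1-[5-({[tert-butyl(diphenyl)silyl]oxy}methyl)-1H-pyrrol-2-yl]-16-methylheptadecan-1-one
Product: 11 1-[5-(hydroxymethyl)-1H-pyrrol-2-yl]-16-methylheptadecan-1-one
Conditions: TBAF, AcOH, THF, 0 °C to rt
Reagents that add atoms: none
Why: Fluoride-mediated cleavage of the silyl ether, buffered with acetic acid so that the acylpyrrole N–H and the ketone meet no strong base, should free the alcohol, which the 5-acyl group stabilises against azafulvene formation.

**Compound list**
1 | 1H-pyrrole-2-carbaldehyde | O=Cc1ccc[nH]1 | starting material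
2 | (1H-pyrrol-2-yl)methanol | OCc1ccc[nH]1 | intermediate
3 | 2-({[tert-butyl(diphenyl)silyl]oxy}methyl)-1H-pyrrole | CC(C)(C)[Si](OCc1ccc[nH]1)(c1ccccc1)c1ccccc1 | intermediate
4 | glutaric anhydride (oxane-2,6-dione) | O=C1CCCC(=O)O1 | starting material
5 | bromo[2-({[tert-butyl(diphenyl)silyl]oxy}methyl)pyrrol-1-yl]magnesium | CC(C)(C)[Si](OCc1cccn1[Mg]Br)(c1ccccc1)c1ccccc1 | intermediate
6 | 5-[5-({[tert-butyl(diphenyl)silyl]oxy}methyl)-1H-pyrrol-2-yl]-5-oxopentanoic acid | OC(=O)CCCC(=O)c1ccc(CO[Si](c2ccccc2)(c2ccccc2)C(C)(C)C)[nH]1 | intermediate
7 | 1,3-dioxoisoindolin-2-yl 5-[5-({[tert-butyl(diphenyl)silyl]oxy}methyl)-1H-pyrrol-2-yl]-5-oxopentanoate | O=C(CCCC(=O)c1ccc(CO[Si](c2ccccc2)(c2ccccc2)C(C)(C)C)[nH]1)ON1C(=O)c2ccccc2C1=O | intermediate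
8 | 13-methyltetradecanoic acid | CC(C)CCCCCCCCCCCC(=O)O | starting material
9 | 1,3-dioxoisoindolin-2-yl 13-methyltetradecanoate | CC(C)CCCCCCCCCCCC(=O)ON1C(=O)c2ccccc2C1=O | intermediate
10 | 1-[5-({[tert-butyl(diphenyl)silyl]oxy}methyl)-1H-pyrrol-2-yl]-16-methylheptadecan-1-one | CC(C)CCCCCCCCCCCCCCC(=O)c1ccc(CO[Si](c2ccccc2)(c2ccccc2)C(C)(C)C)[nH]1 | intermediate
11 | 1-[5-(hydroxymethyl)-1H-pyrrol-2-yl]-16-methylheptadecan-1-one | CC(C)CCCCCCCCCCCCCCC(=O)c1ccc(CO)[nH]1 | target

**Step count**
Total steps: 7. Longest linear sequence: 6 (steps 1, 2, 3, 4, 6, 7).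

**Steps most likely to fail**

Step 6. The limiting ester 7 may be lost to statistical homo-coupling, the alkylnickel intermediate may be protonated by the pyrrole N–H (giving the decarboxylated alkane), or the γ-keto radical may cyclise onto the pyrrole ring. The fallback makes the same chain bond by a classical anodic coupling before any heterocycle is present, and then attaches the pyrrole by acylation. It sets out from 8 and 3 and comes back at 10. Acid 8 is electrolysed with an excess of monomethyl glutarate (mixed Kolbe coupling: smooth Pt electrodes, MeOH, 5–10 % neutralised with NaOMe, high current density, 40–50 °C), which should give methyl 16-methylheptadecanoate F1 after separation from dimethyl octanedioate and the hydrocarbon dimer. Saponification (LiOH, THF/H2O, then acid) should give 16-methylheptadecanoic acid F2, and oxalyl chloride with catalytic DMF in CH2Cl2 should give 16-methylheptadecanoyl chloride F3. F3 is added at −78 to 0 °C to the magnesium pyrrolide 5, generated from 3 (2 equiv) and EtMgBr as in step 3, which should give 10.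

Step 3. The ambident magnesium pyrrolide may be acylated on nitrogen or at a β-carbon, the keto carboxylate may take up a second pyrrolyl unit, or the silyloxy group may be lost through an azafulvene during the acidic work-up. The fallback replaces anhydride opening by chelation-controlled acyl transfer from a 2-pyridyl thioester, with the carboxyl group carried as its methyl ester. It sets out from 3 and comes back at 6. Methyl 5-chloro-5-oxopentanoate with pyridine-2-thiol and Et3N in CH2Cl2 should give methyl 5-oxo-5-(pyridin-2-ylsulfanyl)pentanoate F4. Addition of F4 at −78 °C to 5 (from 3 and EtMgBr, toluene/THF) should give methyl 5-[5-({[tert-butyl(diphenyl)silyl]oxy}methyl)-1H-pyrrol-2-yl]-5-oxopentanoate F5, and LiOH in THF/H2O followed by acidification to pH 4–5 should give 6.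

Step 2. Self-condensation of the acid-sensitive alcohol 2 (loss of water through the azafulvenium ion, leading to dipyrromethane-type oligomers) may outrun O-silylation. The fallback carries the pyrrole nitrogen as its tert-butyl carbamate, which switches off azafulvenium formation while the alcohol is made and silylated. It sets out from 1 and comes back at 3. Boc2O with catalytic DMAP in MeCN should give tert-butyl 2-formyl-1H-pyrrole-1-carboxylate F6. NaBH4 in MeOH/THF at −20 to 0 °C should give tert-butyl 2-(hydroxymethyl)-1H-pyrrole-1-carboxylate F7. TBDPSCl and imidazole in DMF should give tert-butyl 2-({[tert-butyl(diphenyl)silyl]oxy}methyl)-1H-pyrrole-1-carboxylate F8. NaOMe in MeOH/THF at rt should then remove the carbamate and give 3.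

**Further compounds**
F1 | step 6 | methyl 16-methylheptadecanoate | CC(C)CCCCCCCCCCCCCCC(=O)OC
F2 | step 6 | 16-methylheptadecanoic acid | CC(C)CCCCCCCCCCCCCCC(=O)O
F3 | step 6 | 16-methylheptadecanoyl chloride | CC(C)CCCCCCCCCCCCCCC(=O)Cl
F4 | step 3 | methyl 5-oxo-5-(pyridin-2-ylsulfanyl)pentanoate | COC(=O)CCCC(=O)Sc1ccccn1
F5 | step 3 | methyl 5-[5-({[tert-butyl(diphenyl)silyl]oxy}methyl)-1H-pyrrol-2-yl]-5-oxopentanoate | COC(=O)CCCC(=O)c1ccc(CO[Si](c2ccccc2)(c2ccccc2)C(C)(C)C)[nH]1
F6 | step 2 | tert-butyl 2-formyl-1H-pyrrole-1-carboxylate | CC(C)(C)OC(=O)n1cccc1C=O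
F7 | step 2 | tert-butyl 2-(hydroxymethyl)-1H-pyrrole-1-carboxylate | CC(C)(C)OC(=O)n1cccc1CO
F8 | step 2 | tert-butyl 2-({[tert-butyl(diphenyl)silyl]oxy}methyl)-1H-pyrrole-1-carboxylate | CC(C)(C)OC(=O)n1cccc1CO[Si](c1ccccc1)(c1ccccc1)C(C)(C)C
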